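The pentadecyl chain is disconnected between C5′ and C6′ (side-chain carbons counted from C2 of the dihydropyranone ring). A palladium-catalysed alkyl–alkyl Negishi coupling of decylzinc bromide with the primary chloride of (R)-2-(5-chloropentyl)-5,8-dimethoxychroman-4-one joins the two halves in one traceless operation that needs no later redox correction. The step exploits the fact that this bond lies in the unfunctionalised polymethylene chain, five carbons from stereocentre C2 and insulated from the C4 ketone and the benzene ring, so the complete enantiopure chromanone can be carried into it. C2 is set by Noyori hydrogenation and Mitsunobu inversion; the pyranone ring is closed by Friedel–Crafts acylation.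

Key step: step 6

Remark: the target is the (R)-enantiomer at C2; side-chain carbons are numbered C1′ (bonded to C2) to C15′; decylzinc bromide 11 is taken as the commercial 0.5 M solution in THF.

Step 1
Reactants: 1 methyl acetoacetate; 2 1-bromo-4-chlorobutane
Product: 4 methyl 8-chloro-3-oxooctanoate, via acetoacetate dianion 3 (not isolated)
Conditions: NaH, THF, 0 °C; n-BuLi, 0 °C; then 2, 0 °C → rt; aq. HCl work-up
Reagents that add atoms: none
Why: Acetoacetate dianion γ-alkylation: the more basic terminal carbanion of 3 reacts first, and SN2 displacement occurs at the C–Br end of 2 because bromide is by far the better leaving group, which leaves the primary chloride as the handle for the key step.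

Step 2
Reactants: 4 methyl 8-chloro-3-oxooctanoate
Product: 5 methyl (S)-8-chloro-3-hydroxyoctanoate
Conditions: H2 (4 atm), RuCl2[(S)-BINAP] (0.5 mol %), MeOH, 80 °C
Reagents that add atoms: none
Why: Noyori asymmetric hydrogenation of a β-keto ester: the substrate chelates to ruthenium and (S)-BINAP directs hydride to the carbonyl face that gives the (S)-carbinol (the established sense for 3-oxoalkanoates, where (R)-BINAP gives the (R)-alcohol), while the primary alkyl chloride is inert.

Step 3
Reactants: 5 methyl (S)-8-chloro-3-hydroxyoctanoate; 6 2,5-dimethoxyphenol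
Product: 7 methyl (R)-8-chloro-3-(2,5-dimethoxyphenoxy)octanoate
Conditions: PPh3, DIAD, THF, 0 °C → rt
Reagents that add atoms: none
Why: Mitsunobu etherification: the phenoxide of 6 displaces the alkoxyphosphonium leaving group of 5 by SN2 with inversion, turning the (S)-carbinol into the (R)-aryl ether that becomes C2 of the target.

Step 4
Reactants: 7 methyl (R)-8-chloro-3-(2,5-dimethoxyphenoxy)octanoate
Product: 8 (R)-8-chloro-3-(2,5-dimethoxyphenoxy)octanoic acid
Conditions: LiOH·H2O, THF/H2O, 0 °C → rt; then aq. HCl to pH 2
Reagents that add atoms: lithium hydroxide, [Li+].[OH-]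
Why: Saponification (BAc2 ester hydrolysis) is far faster than α-deprotonation, so neither β-elimination of the aryloxide nor substitution of the primary chloride should interfere, and the stereocentre is not involved.

Step 5
Reactants: 8 (R)-8-chloro-3-(2,5-dimethoxyphenoxy)octanoic acid
Product: 10 (R)-2-(5-chloropentyl)-5,8-dimethoxychroman-4-one, via acyl trifluoroacetate 9 (not isolated)
Conditions: TFAA, CH2Cl2, 0 °C → rt
Reagents that add atoms: none
Why: Intramolecular Friedel–Crafts acylation through the mixed anhydride 9: the only free position ortho to the ether oxygen (C6 of the aryl ring, activated by the two flanking alkoxy groups) attacks to close the six-membered pyranone ring, and the stereocentre is a spectator.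

Step 6
Reactants: 10 (R)-2-(5-chloropentyl)-5,8-dimethoxychroman-4-one; 11 decylzinc bromide
Product: 12 (R)-5,8-dimethoxy-2-pentadecylchroman-4-one
Conditions: Pd2(dba)3 (2 mol %), tricyclopentylphosphine (8 mol %), N-methylimidazole, THF/NMP (2:1), 80 °C
Reagents that add atoms: none
Why: Pd(0) bearing the electron-rich, bulky tricyclopentylphosphine inserts into the primary C–Cl bond of 10 by an SN2-type oxidative addition, the N-methylimidazole-activated decylzinc bromide transmetalates, and reductive elimination forms the C(sp3)–C(sp3) bond between side-chain carbons C5′ and C6′ faster than β-hydride elimination. The closest known reaction type is the palladium-catalysed Negishi alkyl–alkyl coupling of unactivated primary alkyl chlorides, bromides, iodides and tosylates with alkylzinc halides, here only applied to a chloride that carries a distant chromanone. No ring is closed and no stereocentre is created; the C2 stereocentre lies five carbons from the reacting carbon and is not touched. The step needs chemoselectivity for the C–Cl bond over the C4 ketone and must not open the pyranone ring by retro-oxa-Michael reaction: alkylzinc halides do not add to ketones, the C4 carbonyl is further deactivated by conjugation with O1 and the 5-methoxy group, and the medium contains no base stronger than N-methylimidazole. The unbranched primary chloride, free of β-heteroatoms, should give clean oxidative addition, and the zinc reagent, the inexpensive partner, can be used in excess.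

Step 7
Reactants: 12 (R)-5,8-dimethoxy-2-pentadecylchroman-4-one
Product: 14 (R)-5,8-dihydroxy-2-pentadecylchroman-4-one, via bis(dibromoboryl) ether 13 (not isolated)
Conditions: BBr3 (5 equiv), CH2Cl2, −78 °C → rt; then H2O, under N2
Reagents that add atoms: none
Why: Boron tribromide ether cleavage: bromide attacks the methyl groups of the Lewis acid-complexed aryl methyl ethers (the 5-methoxy assisted by chelation to the C4 carbonyl), which is faster than cleavage of the secondary C2–O1 bond whose oxygen is deactivated by conjugation to the ketone, and hydrolysis of 13 releases the hydroquinone without touching C2.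

Compound list
1 | methyl acetoacetate | CC(=O)CC(=O)OC | starting material
2 | 1-bromo-4-chlorobutane | ClCCCCBr | starting material
3 | sodium lithium dianion of methyl acetoacetate | [Na+].[Li+].C=C([O-])C=C([O-])OC | intermediate
4 | methyl 8-chloro-3-oxooctanoate | ClCCCCCC(=O)CC(=O)OC | intermediate
5 | methyl (S)-8-chloro-3-hydroxyoctanoate | ClCCCCC[C@H](O)CC(=O)OC | intermediate
6 | 2,5-dimethoxyphenol | COc1ccc(OC)c(O)c1 | starting material
7 | methyl (R)-8-chloro-3-(2,5-dimethoxyphenoxy)octanoate | ClCCCCC[C@@H](Oc1cc(OC)ccc1OC)CC(=O)OC | intermediate
8 | (R)-8-chloro-3-(2,5-dimethoxyphenoxy)octanoic acid | ClCCCCC[C@@H](Oc1cc(OC)ccc1OC)CC(=O)O | intermediate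
9 | (R)-8-chloro-3-(2,5-dimethoxyphenoxy)octanoic trifluoroacetic anhydride | ClCCCCC[C@@H](Oc1cc(OC)ccc1OC)CC(=O)OC(=O)C(F)(F)F | intermediate
10 | (R)-2-(5-chloropentyl)-5,8-dimethoxychroman-4-one | ClCCCCC[C@@H]1CC(=O)c2c(OC)ccc(OC)c2O1 | intermediate
11 | decylzinc bromide | CCCCCCCCCC[Zn]Br | starting material
12 | (R)-5,8-dimethoxy-2-pentadecylchroman-4-one | CCCCCCCCCCCCCCC[C@@H]1CC(=O)c2c(OC)ccc(OC)c2O1 | intermediate
13 | (R)-5,8-bis(dibromoboryloxy)-2-pentadecylchroman-4-one | CCCCCCCCCCCCCCC[C@@H]1CC(=O)c2c(OB(Br)Br)ccc(OB(Br)Br)c2O1 | intermediate
14 | (R)-5,8-dihydroxy-2-pentadecylchroman-4-one | CCCCCCCCCCCCCCC[C@@H]1CC(=O)c2c(O)ccc(O)c2O1 | target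

Total step count: 7. Longest linear sequence: 7 steps (1 → 14); 2, 6 and 11 enter as commercial partners.

Steps most likely to fail

Step 6 (key step). Oxidative addition into the primary C–Cl bond may be slow, so that β-hydride elimination or protodemetalation of the alkylpalladium competes, and the ketone may enolise slowly at 80 °C. The fallback sets out from 10 and returns at 12. Halide exchange with NaI in acetone at reflux should give (R)-2-(5-iodopentyl)-5,8-dimethoxychroman-4-one F1. F1 is then joined to dec-1-ene (C=CCCCCCCCC) by nickel-hydride reductive hydroalkylation (NiBr2·diglyme, bipyridine ligand, (EtO)2MeSiH, Na2CO3, DMA, rt). The terminal alkene is hydrometalated anti-Markovnikov and acts as the primary alkyl nucleophile, so the same C5′–C6′ bond forms at room temperature without an organozinc reagent.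

Step 3. The Mitsunobu betaine may dehydrate the β-hydroxy ester to the enoate by β-elimination instead of giving substitution. The fallback sets out from 5 and returns at 8, which makes step 4 unnecessary. LiBH4 (THF, 0 °C → rt) should reduce the ester to (S)-8-chlorooctane-1,3-diol F2. Selective silylation of the primary hydroxyl (TBSCl, imidazole, CH2Cl2, 0 °C) should give (S)-1-[(tert-butyldimethylsilyl)oxy]-8-chlorooctan-3-ol F3. Mitsunobu etherification with 6 (PPh3, DIAD, THF), now on a carbinol without acidic α-hydrogens so that elimination is shut off, should give with inversion (R)-tert-butyl{[8-chloro-3-(2,5-dimethoxyphenoxy)octyl]oxy}dimethylsilane F4. TBAF (THF) should release (R)-8-chloro-3-(2,5-dimethoxyphenoxy)octan-1-ol F5. Oxidation with TEMPO/PhI(OAc)2 in MeCN/H2O should pass through the transient (R)-8-chloro-3-(2,5-dimethoxyphenoxy)octanal F6 to acid 8.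

Step 7. The Lewis acid may open the dihydropyranone ring at the C2–O1 bond with erosion of configuration, the 8-methoxy group may be cleaved incompletely, and the hydroquinone may oxidise in air during work-up. The fallback sets out from 12 and returns at 14. Oxidative demethylation of the para-dimethoxyarene with ceric ammonium nitrate (MeCN/H2O, 0 °C) should give (R)-2-pentadecyl-2,3-dihydro-4H-chromene-4,5,8-trione F7. Reduction of the quinone with aqueous Na2S2O4 (EtOAc/H2O, rt, under N2) then gives the hydroquinone; no Lewis acid touches the ring.

Further compounds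
F1 | step 6 | (R)-2-(5-iodopentyl)-5,8-dimethoxychroman-4-one | ICCCCC[C@@H]1CC(=O)c2c(OC)ccc(OC)c2O1
F2 | step 3 | (S)-8-chlorooctane-1,3-diol | ClCCCCC[C@H](O)CCO
F3 | step 3 | (S)-1-[(tert-butyldimethylsilyl)oxy]-8-chlorooctan-3-ol | ClCCCCC[C@H](O)CCO[Si](C)(C)C(C)(C)C
F4 | step 3 | (R)-tert-butyl{[8-chloro-3-(2,5-dimethoxyphenoxy)octyl]oxy}dimethylsilane | ClCCCCC[C@@H](Oc1cc(OC)ccc1OC)CCO[Si](C)(C)C(C)(C)C
F5 | step 3 | (R)-8-chloro-3-(2,5-dimethoxyphenoxy)octan-1-ol | ClCCCCC[C@@H](Oc1cc(OC)ccc1OC)CCO
F6 | step 3 | (R)-8-chloro-3-(2,5-dimethoxyphenoxy)octanal | ClCCCCC[C@@H](Oc1cc(OC)ccc1OC)CC=O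
F7 | step 7 | (R)-2-pentadecyl-2,3-dihydro-4H-chromene-4,5,8-trione | CCCCCCCCCCCCCCC[C@@H]1CC(=O)C2=C(O1)C(=O)C=CC2=O
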